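The earlier runs and the new flask stem from a simulated flask for substances that don't exist; noise was put on by code.

The ratio of product to starting material is what I follow through these runs, and over its last two readings it stands at 0.441 in the red run but at 1.11 in the green run, which carries more coupling partner and less protic impurity.

in all of them: starting material 0.20 M; catalyst 0.18 mM
- grey: coupling partner 0.70 M; protic impurity 0.010 M; run made earlier
- green: coupling partner 1.1 M; protic impurity 0.010 M; run made earlier
- red: coupling partner 0.50 M; protic impurity 0.020 M; run made earlier
- flask: coupling partner 0.500 M; protic impurity 0.0100 M; time 3.0 min

| run | time / min | starting material / % | product / % |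
|---|---|---|---|
| grey | 0.250 | 65 | 33 |
| grey | 0.333 | 63 | 40 |
| grey | 0.500 | 62 | 39 |
| grey | 0.833 | 59 | 38 |
| grey | 1.33 | 61 | 37 |
| grey | 2.00 | 59 | 38 |
| grey | 3.00 | 61 | 38 |
| green | 0.167 | 56 | 45 |
| green | 0.500 | 50 | 53 |
| green | 0.833 | 50 | 50 |
| green | 1.33 | 51 | 51 |
| green | 2.00 | 49 | 50 |
| green | 2.50 | 48 | 52 |
| green | 3.00 | 47 | 53 |
| red | 0.250 | 71 | 24 |
| red | 0.833 | 69 | 34 |
| red | 1.33 | 72 | 31 |
| red | 2.00 | 72 | 31 |
| red | 3.00 | 71 | 32 |

(standard deviation of a reading: 1.5 percentage points)

- steps under discussion: starting material + coupling partner + catalyst <-> product + catalyst; coupling partner + protic impurity -> quenched reagent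

- the largest share of what was charged as starting material, at 3.0 min belongs to (starting material / product)
- the largest share itself, whichever of these holds it, in percent of the starting material charged

Two rates make that ratio: the forward rate of the catalysed step goes with c(starting material) · c(coupling partner), the backward rate with c(product), and the catalyst multiplies both alike, so where they are equal the ratio is flat and follows the free coupling partner. I assume each protic impurity has taken one coupling partner, and I define:

K = c(product) / [c(starting material) · c(free coupling partner)]

c(free coupling partner) = c(coupling partner charged) − c(protic impurity charged) − c(product)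

Over the last two readings this gives 1.03 M⁻¹ for grey, 1.12 M⁻¹ for green and 1.06 M⁻¹ for red. I carry their mean, 1.07 M⁻¹, as the plateau constant, product over starting material per unit of free coupling partner, which is the equilibrium constant of the step, read from the readings.

The red run, charged with the flask's 0.50 M of coupling partner but twice its protic impurity, is flat by 0.833 min, well before 3.0 min, so I take the flask to be on its plateau, under thermodynamic control. With f the share turned into product and 0.490 M of coupling partner after the quench, the flask obeys a quadratic in f:

f / (1 − f) = K · (0.490 M − 0.20 M · f)

f = 31.4%

So I expect starting material to keep the larger share, at 68.6%.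

The forecast says starting material at 69%, holding that “This indicates equilibrium rather than catalyst death”. The flask gives starting material at 68.8%.

    starting material + coupling partner + catalyst ⇌ product + catalyst, rate k1*[starting material]*[coupling partner]*[catalyst] forward; the back reaction follows from the equilibrium constant (K = 1.06 M⁻¹, k = 481 M⁻² s⁻¹)
    coupling partner + protic impurity → quenched reagent (k = 5.39 M⁻¹ s⁻¹)

In the flask the relaxation half-life of the step, both directions together, is 0.0884 min, short against 3.0 min, and starting material stands at 68.8% after 1.50 min and at 68.8% after 30.0 min. K times the 0.428 M of coupling partner left in the flask gives a ratio of 0.458, and the flask shows 0.453. For a neighbour flask charged with 2.0 M of coupling partner, the same quadratic gives 66.5% product, and that neighbour holds 66.3%.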